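**Plan**
1. The retrosynthesis first cuts the central C(sp2)–C(sp2) single bond of the (E,E)-diene. This gives two C10 halves, a 6-vinyloxane and an (E)-alkenyl pinacolboronate on the cyclohexane, which are joined unprotected in the last step by an oxidative Heck vinylation.
2. The enabling feature is oxane carbon C6, bonded to O1, C5, a methyl group and the vinyl group, which carries no hydrogen. The vinyl group must therefore bond at its CH2 terminus, β-hydride loss can only give the conjugated (E)-alkene, and no allylic C–H exists. Both C–Br bonds are equatorial and adjoin fully substituted carbons (oxane C2, cyclohexane C1), so they stay inert.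
3. In the oxane ring, O1–C2 and C3–Br are cut back to (R)-linalool, and one biomimetic 6-endo bromoetherification closes the ring. C6 comes from the chiral pool; C3 comes from the chair transition state plus separation.
4. In the cyclohexane half the cuts are C=CH(B) (boron–Wittig), C1–CH3 (Grignard), C2–Br (NBS) and two ring bonds (Diels–Alder of two butenone-derived C4 units). The ring arises first.
5. Stereochemistry is relayed. The Diels–Alder catalyst sets C4, C4 directs axial bromination at C2, and the C2–Br bond directs methyl addition at C1 to give the cis-bromohydrin. C4 is then inverted by equilibration α to the acetyl group, giving the chair with acetyl, Br and CH3 equatorial.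
6. The trisubstituted alkene geometry is fixed in the boron–Wittig step and retained. The disubstituted alkene geometry arises from syn insertion and syn elimination in the coupling.

Key step: step 9

Assumption: the (S)-configured oxazaborolidinium catalyst is taken to give (R)-cyclohex-3-ene-1-carbonyl adducts from acrylate- and vinyl-ketone-type dienophiles, so the (S)-catalyst is specified in step 2. If the sense were opposite, the antipodal catalyst would be used with no other change.

Step 1
Reactants: 1 but-3-en-2-one
Product: 2 2-(triisopropylsilyloxy)buta-1,3-diene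
Conditions: TIPSOTf, Et3N, Et2O, 0 °C → rt
Reagents that add atoms: triisopropylsilyl trifluoromethanesulfonate, CC(C)[Si](OS(=O)(=O)C(F)(F)F)(C(C)C)C(C)C
Why: Silyl enol ether formation by soft enolisation removes a methyl proton of the enone and gives the 2-silyloxydiene, the bulky silyl group being chosen because it survives the acidic catalyst of step 2, and no stereocentre is formed.

Step 2
Reactants: 2 2-(triisopropylsilyloxy)buta-1,3-diene; 1 but-3-en-2-one
Product: 3 (R)-1-[4-(triisopropylsilyloxy)cyclohex-3-en-1-yl]ethan-1-one
Conditions: (S)-3,3-diphenyl-1-(2-methylphenyl)tetrahydro-1H,3H-pyrrolo[1,2-c][1,3,2]oxazaborole (20 mol %), Tf2NH (18 mol %), CH2Cl2, −78 → −40 °C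
Reagents that add atoms: none
Why: In this catalytic enantioselective Diels–Alder reaction the cationic oxazaborolidine binds the enone carbonyl and shields one alkene face, the large terminal coefficient of the 2-silyloxydiene gives the 1,4-("para") adduct, and the catalyst alone sets the single stereocentre while the ring ketone stays masked as a regiodefined enol ether.

Step 3
Reactants: 3 (R)-1-[4-(triisopropylsilyloxy)cyclohex-3-en-1-yl]ethan-1-one
Product: 4 (2S,4R)-4-acetyl-2-bromocyclohexan-1-one (Br axial, trans to the equatorial acetyl group)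
Conditions: NBS, THF, −78 → −20 °C; aqueous work-up; used at once
Reagents that add atoms: N-bromosuccinimide, O=C1CCC(=O)N1Br
Why: In this electrophilic α-bromination of a silyl enol ether the position of the enol double bond fixes the site, and stereoelectronically preferred axial attack on the half-chair with a pseudo-equatorial acetyl group places bromine axial and trans to that group (2S).

Step 4
Reactants: 4 (2S,4R)-4-acetyl-2-bromocyclohexan-1-one
Product: 5 1-[(1R,3S,4R)-3-bromo-4-hydroxy-4-methylcyclohexyl]ethan-1-one (OH and Br cis; acetyl and OH equatorial, Br and CH3 axial)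
Conditions: MeMgBr (1.05 equiv, slow addition), Et2O/toluene, −78 °C; AcOH quench at −78 °C; chromatography
Reagents that add atoms: methylmagnesium bromide, C[Mg]Br
Why: In this Grignard addition under polar Felkin–Anh (Cornforth-type) control the α-bromocyclohexanone carbonyl is much more electrophilic than the branched methyl ketone, methyl enters anti to the axial C–Br bond to give the cis-bromohydrin (4R), and chromatography here removes the all-equatorial diastereomer that would arise from any equatorial bromide and would belong to the enantiomeric series.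

Step 5
Reactants: 5 1-[(1R,3S,4R)-3-bromo-4-hydroxy-4-methylcyclohexyl]ethan-1-one
Product: 6 1-[(1S,3S,4R)-3-bromo-4-hydroxy-4-methylcyclohexyl]ethan-1-one (acetyl, Br and CH3 equatorial, OH axial)
Conditions: K2CO3 (0.3 equiv), MeOH, rt; residual 5 separated and resubmitted
Reagents that add atoms: none
Why: Base-catalysed epimerisation α to the acetyl group under thermodynamic control inverts the acetyl-bearing carbon and leads to the chair with three equatorial groups, a cis-bromohydrin cannot close to an epoxide, and in methanol reprotonation of the enolate should outrun 1,3-displacement of bromide.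

Step 6
Reactants: 6 1-[(1S,3S,4R)-3-bromo-4-hydroxy-4-methylcyclohexyl]ethan-1-one
Product: 7 1-[(1S,3S,4R)-3-bromo-4-methyl-4-(trimethylsilyloxy)cyclohexyl]ethan-1-one
Conditions: 1-(trimethylsilyl)imidazole, CH2Cl2, rt
Reagents that add atoms: 1-(trimethylsilyl)imidazole, C[Si](C)(C)n1ccnc1
Why: Silyl ether protection with a neutral but powerful silyl donor covers the hindered tertiary alcohol before the carbanion chemistry of step 7 without enolising the ketone or touching a stereocentre.

Step 7
Reactants: 7 1-[(1S,3S,4R)-3-bromo-4-methyl-4-(trimethylsilyloxy)cyclohexyl]ethan-1-one; 8 bis(4,4,5,5-tetramethyl-1,3,2-dioxaborolan-2-yl)methane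
Product: 10 (1R,2S,4S)-2-bromo-1-methyl-4-[(E)-1-(4,4,5,5-tetramethyl-1,3,2-dioxaborolan-2-yl)prop-1-en-2-yl]cyclohexan-1-ol, via O-trimethylsilyl alkenylboronate 9 (not isolated)
Conditions: 8, lithium 2,2,6,6-tetramethylpiperidide, THF, 0 °C; then 7, −78 °C → rt; then 1 M HCl, THF, 0 °C
Reagents that add atoms: none
Why: In this boron–Wittig olefination the lithiated geminal diboronate adds to the methyl ketone and syn B–O elimination proceeds through the arrangement that keeps the remaining boryl group away from the cyclohexyl residue, which should give the (E)-trisubstituted alkenylboronate, while the equatorial bromide has no antiperiplanar hydrogen to lose and dilute acid then removes the silyl ether.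

Step 8
Reactants: 11 (R)-(−)-linalool
Product: 12 (3S,6R)-3-bromo-6-ethenyl-2,2,6-trimethyloxane (Br and vinyl equatorial and trans, C6 methyl axial)
Conditions: 2,4,4,6-tetrabromocyclohexa-2,5-dien-1-one, MeNO2, 0 °C → rt, dark; chromatography
Reagents that add atoms: 2,4,4,6-tetrabromocyclohexa-2,5-dien-1-one, O=C1C(Br)=CC(Br)(Br)C=C1Br
Why: In this biomimetic bromoetherification the bromonium ion forms on the electron-rich trisubstituted alkene and is opened anti by the tertiary hydroxyl at its tertiary carbon (6-endo) through a chair with equatorial Br, C6 is carried over unchanged from linalool, and C3 is only weakly biased because vinyl and methyl are similar in size, so the C3 epimer and the 5-exo oxolanes have to be removed by chromatography.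

Step 9
Reactants: 10 (1R,2S,4S)-2-bromo-1-methyl-4-[(E)-1-(4,4,5,5-tetramethyl-1,3,2-dioxaborolan-2-yl)prop-1-en-2-yl]cyclohexan-1-ol; 12 (3S,6R)-3-bromo-6-ethenyl-2,2,6-trimethyloxane
Product: 13 (1R,2S,4S)-2-bromo-4-{(2E,4E)-5-[(2R,5S)-5-bromo-2,6,6-trimethyloxan-2-yl]penta-2,4-dien-2-yl}-1-methylcyclohexan-1-ol
Conditions: Pd(OAc)2·[1,2-bis(phenylsulfinyl)ethane] (10 mol %), 1,4-benzoquinone (2 equiv), AcOH (4 equiv), 1,4-dioxane, rt → 45 °C
Reagents that add atoms: none
Why: The alkenyl group of 10 passes from boron to divalent palladium with retention of its (E)-geometry, the vinyl group of 12 coordinates and inserts syn into the Pd–C bond so that the new C–C bond forms at its CH2 terminus, and rotation followed by syn β-hydride elimination releases the (E,E)-diene, after which benzoquinone and AcOH return zerovalent palladium to Pd(OAc)2. The closest known reaction type is the oxidative Heck (boron-Heck) vinylation of terminal alkenes with alkenylboronic esters under bis-sulfoxide/Pd(OAc)2 catalysis, and Heck reactions of tertiary allylic alcohols and ethers show that a fully substituted allylic carbon is tolerated. No ring is closed and no stereocentre is formed; the five existing stereocentres are spectators, the trisubstituted alkene keeps the geometry fixed in step 7, and the new disubstituted alkene should be (E) because the conformer that eliminates holds the oxane and the alkenyl residue apart. Regioselectivity is secured by oxane C6, whose four non-hydrogen substituents block bond formation at the internal vinyl carbon, and the same carbon offers no β-hydrogen and no allylic C–H, so a skipped diene, chain walking and allylic C–H acetoxylation cannot compete. Chemoselectivity towards the two secondary bromides rests on the oxidising, base-free medium, in which zerovalent palladium is short-lived, and on both C–Br bonds being equatorial and flanked by fully substituted carbons without an antiperiplanar hydrogen, while the cis-bromohydrin cannot form an epoxide and the free tertiary alcohol needs no protection. The ring oxygen on C6 is a poor leaving group, so β-hydride loss should outrun β-alkoxide loss.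

**Compound list**
1 | but-3-en-2-one | CC(=O)C=C | starting material
2 | 2-(triisopropylsilyloxy)buta-1,3-diene | C=CC(=C)O[Si](C(C)C)(C(C)C)C(C)C | intermediate
3 | (R)-1-[4-(triisopropylsilyloxy)cyclohex-3-en-1-yl]ethan-1-one | CC(=O)[C@H]1CC=C(O[Si](C(C)C)(C(C)C)C(C)C)CC1 | intermediate
4 | (2S,4R)-4-acetyl-2-bromocyclohexan-1-one | CC(=O)[C@@H]1CCC(=O)[C@@H](Br)C1 | intermediate
5 | 1-[(1R,3S,4R)-3-bromo-4-hydroxy-4-methylcyclohexyl]ethan-1-one | CC(=O)[C@@H]1CC[C@@](C)(O)[C@@H](Br)C1 | intermediate
6 | 1-[(1S,3S,4R)-3-bromo-4-hydroxy-4-methylcyclohexyl]ethan-1-one | CC(=O)[C@H]1CC[C@@](C)(O)[C@@H](Br)C1 | intermediate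
7 | 1-[(1S,3S,4R)-3-bromo-4-methyl-4-(trimethylsilyloxy)cyclohexyl]ethan-1-one | CC(=O)[C@H]1CC[C@@](C)(O[Si](C)(C)C)[C@@H](Br)C1 | intermediate
8 | bis(4,4,5,5-tetramethyl-1,3,2-dioxaborolan-2-yl)methane | CC1(C)OB(CB2OC(C)(C)C(C)(C)O2)OC1(C)C | starting material
9 | 2-{(E)-2-[(1S,3S,4R)-3-bromo-4-methyl-4-(trimethylsilyloxy)cyclohexyl]prop-1-en-1-yl}-4,4,5,5-tetramethyl-1,3,2-dioxaborolane | C/C(=C\B1OC(C)(C)C(C)(C)O1)[C@H]1CC[C@@](C)(O[Si](C)(C)C)[C@@H](Br)C1 | intermediate
10 | (1R,2S,4S)-2-bromo-1-methyl-4-[(E)-1-(4,4,5,5-tetramethyl-1,3,2-dioxaborolan-2-yl)prop-1-en-2-yl]cyclohexan-1-ol | C/C(=C\B1OC(C)(C)C(C)(C)O1)[C@H]1CC[C@@](C)(O)[C@@H](Br)C1 | intermediate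
11 | (R)-(−)-linalool, (3R)-3,7-dimethylocta-1,6-dien-3-ol | C=C[C@](C)(O)CCC=C(C)C | starting material
12 | (3S,6R)-3-bromo-6-ethenyl-2,2,6-trimethyloxane | C=C[C@@]1(C)CC[C@H](Br)C(C)(C)O1 | intermediate
13 | (1R,2S,4S)-2-bromo-4-{(2E,4E)-5-[(2R,5S)-5-bromo-2,6,6-trimethyloxan-2-yl]penta-2,4-dien-2-yl}-1-methylcyclohexan-1-ol | C/C(=C\C=C\[C@@]1(C)CC[C@H](Br)C(C)(C)O1)[C@H]1CC[C@@](C)(O)[C@@H](Br)C1 | target

Total step count: 9. Longest linear sequence: 8 (steps 1–7 and 9).

**Steps most likely to fail**

Step 9. Insertion of the hindered vinyl group may be slow, so that oxidative homocoupling or protodeboronation of the boronate takes over. Loss of the ring alkoxide from the alkylpalladium intermediate could also open the oxane. The fallback sets out from 12. Ozonolysis of the vinyl group (O3, CH2Cl2, −78 °C; Me2S) gives (2R,5S)-5-bromo-2,6,6-trimethyloxane-2-carbaldehyde F1. Takai olefination (CrCl2, CHI3, THF, 0 °C → rt) gives (3S,6R)-3-bromo-6-[(E)-2-iodoethenyl]-2,2,6-trimethyloxane F2. Suzuki–Miyaura coupling of F2 with 10 (Pd(dppf)Cl2, K3PO4, THF/H2O, rt) forms the same bond between two prefunctionalised alkenyl partners and comes back to the route at 13.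

Step 4. The Grignard reagent may also attack the acetyl carbonyl. It may instead enolise the bromoketone, with loss of configuration at the bromine-bearing carbon, or trigger an intramolecular aldol reaction between the two ketones. The fallback sets out from 2 and removes the second ketone.
- Diels–Alder reaction with methyl acrylate under the catalyst of step 2 gives methyl (R)-4-(triisopropylsilyloxy)cyclohex-3-ene-1-carboxylate F3.
- NBS as in step 3 gives methyl (1R,3S)-3-bromo-4-oxocyclohexane-1-carboxylate F4.
- MeMgBr at −78 °C, to which the ester is inert, gives methyl (1R,3S,4R)-3-bromo-4-hydroxy-4-methylcyclohexane-1-carboxylate F5.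
- MeNH(OMe)·HCl with i-PrMgCl (THF, −20 °C) gives the Weinreb amide (1R,3S,4R)-3-bromo-4-hydroxy-N-methoxy-N,4-dimethylcyclohexane-1-carboxamide F6.
- MeMgBr (THF, −20 → 0 °C) converts F6 into the methyl ketone and comes back to the route at 5.

Step 8. Poor regioselectivity (5-exo against 6-endo closure) and poor facial selectivity at the bromonium stage may leave little of the wanted isomer. The fallback sets out from 11 and puts the C3 centre under reagent control. Shi epoxidation of the trisubstituted alkene (D-fructose-derived ketone, Oxone, buffered MeCN/H2O, 0 °C) gives (3R)-5-[(2R)-3,3-dimethyloxiran-2-yl]-3-methylpent-1-en-3-ol F7. Acid-catalysed opening at the tertiary epoxide carbon (camphorsulfonic acid, CH2Cl2, 0 °C) gives (3R,6R)-6-ethenyl-2,2,6-trimethyloxan-3-ol F8. The furanoid regioisomer, a tertiary alcohol, is separated at this stage. Appel-type bromination with inversion (CBr4, P(n-C8H17)3, toluene, 70 °C) comes back to the route at 12.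

**Further compounds**
F1 | step 9 | (2R,5S)-5-bromo-2,6,6-trimethyloxane-2-carbaldehyde | O=C[C@@]1(C)CC[C@H](Br)C(C)(C)O1
F2 | step 9 | (3S,6R)-3-bromo-6-[(E)-2-iodoethenyl]-2,2,6-trimethyloxane | I/C=C/[C@@]1(C)CC[C@H](Br)C(C)(C)O1
F3 | step 4 | methyl (R)-4-(triisopropylsilyloxy)cyclohex-3-ene-1-carboxylate | COC(=O)[C@H]1CC=C(O[Si](C(C)C)(C(C)C)C(C)C)CC1
F4 | step 4 | methyl (1R,3S)-3-bromo-4-oxocyclohexane-1-carboxylate | COC(=O)[C@@H]1CCC(=O)[C@@H](Br)C1
F5 | step 4 | methyl (1R,3S,4R)-3-bromo-4-hydroxy-4-methylcyclohexane-1-carboxylate | COC(=O)[C@@H]1CC[C@@](C)(O)[C@@H](Br)C1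
F6 | step 4 | (1R,3S,4R)-3-bromo-4-hydroxy-N-methoxy-N,4-dimethylcyclohexane-1-carboxamide | CON(C)C(=O)[C@@H]1CC[C@@](C)(O)[C@@H](Br)C1
F7 | step 8 | (3R)-5-[(2R)-3,3-dimethyloxiran-2-yl]-3-methylpent-1-en-3-ol | C=C[C@](C)(O)CC[C@H]1OC1(C)C
F8 | step 8 | (3R,6R)-6-ethenyl-2,2,6-trimethyloxan-3-ol | C=C[C@@]1(C)CC[C@@H](O)C(C)(C)O1
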